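# Proposed total synthesis of CNP0119865.1 (38)

## Analysis of the target

The target 38 is a dibrominated C20 tertiary alcohol. A trans-fused hydrindane (six-membered ring C10/C12/C13/C14/C15/C17, five-membered ring C7/C8/C9/C10/C17; carbons are numbered C1 to C20 in the order of the SMILES string) carries at C7 an exocyclic (E)-alkene C5=C6 that is part of a 4-bromo-3,3-dimethylcyclohexylidene ring (C2/C4/C5/C18/C19/C20). There are six stereocentres: C7, C10, C12, C15 and C17 on the bicycle and C20 in the outer ring. In the chair of the six-membered ring the angular methyl C11 is axial and anti to H17, the C12 bromide is equatorial and cis to C11, the C15 hydroxyl is axial and 1,3-syn to C11 with methyl C16 equatorial, and the C6 substituent on C7 is pseudo-equatorial, cis to H17. C20 lies five bonds from the nearest other stereocentre, so only a reagent can set it, and the alkene geometry is defined by nothing more than the difference between C4 (next to the quaternary C2) and C18. Both bromides are secondary and neopentyl (next to C10 and to C2), hard to install by substitution and prone to elimination or 1,2-shift once activated; the tertiary alcohol dehydrates easily and the trisubstituted alkene can move into the ring under acid. The difficulty therefore lies in the quaternary C10 wedged between C12 and the ring fusion, in the two neopentyl C–Br bonds, and in the remote pair of alkene geometry and C20. The strategy rests on the row C12–C10–C17–C15 of the six-membered ring: the adjacent carbons C10 (methyl C11, arm C9) and C17 (H, arm C7) sit between the two heteroatom-bearing carbons C12 and C15, which is the pattern left when an E-configured 2-methyl-2-enal adds to a 1,4-dioxygenated butadiene.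

## Retrosynthetic reasoning

**38 ⇒ 37 ⇒ 36 ⇒ 35 (C20–Br).** The last operation only frees the C15 hydroxyl of silyl ether 37. The C20–Br bond of 37 is traced back, with inversion, to the C20–O bond of alcohol 36, and 36 to ketone 35. The substrate cannot control C20, but in 35 it is a carbonyl carbon flanked by the quaternary C2 and the methylene C19, a good case for catalyst-controlled hydride transfer. The forward sequence must reduce from one face and then substitute at a neopentyl carbon without elimination.

**35 ⇒ 34 (C18–C19).** The outer ring is opened at C18–C19 to chloro ketone 34. This bond is chosen because the methyl ketone of 34 can enolise in one direction only (C2 is quaternary) and because closing here leaves C5=C6 untouched, so an alkene geometry set earlier is carried into the ring. 34 comes from methyl ketone 32 through allylic alcohol 33.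

**32 ⇒ 31 ⇒ 28 (C2–C4).** Methyl ketone 32 is the acid 31 with one more carbon (C19), and 31 is the product of a [3,3] shift of isobutyrate 28. Cutting C2–C4 gives three things at once: the quaternary C2 with both methyl groups, C20 as a carbonyl carbon, and the geometry of C5=C6, which a chair transition state fixes with C4 trans to C7. An olefination of a preformed ring ketone was not used because the two α-methylenes of a 3,3-dimethylcyclohexanone differ too little to control the geometry.

**28 ⇒ 27 ⇒ 22 + 25 (C5–C6).** The allylic ester 28 comes from alcohol 27, made by adding the C4/C5/C18 unit of bromide 25 to the aldehyde carbon C6 of 22. The carbinol centre formed at C6 needs no control, since it becomes sp2 in the rearrangement.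

**22 ⇒ 19 (C7–C8).** The cyclopentane is opened at C7–C8 to the bromo aldehyde 19. C7 is α to the C6 aldehyde and C8 is a primary bromide, so a 5-exo alkylation closes the ring. The two arms are trans-diequatorial on the cyclohexane, so the fusion is trans by construction. In 19 both lower-face axial positions (C11 on C10, the silyloxy group on C15) are occupied, and this directs the C6 group to the side of H17.

**19 ⇒ 16 ⇒ 15 ⇒ 13 ⇒ 12 ⇒ 11 (C15–C16 and C12–Br).** The C15 carbinol of 16 is cut at C15–C16 to ketone 15. In 15 the equatorial C12 bromide and the two equatorial arms lock the chair with C11 axial, so a methyl nucleophile must enter equatorially. The C12–Br bond of 13 is traced back with inversion to the C12–O bond of 12, whose oxygen the cycloaddition places on the face opposite to the one bromine needs. The two secondary hydroxyls of diol 11 are told apart by silylation of the unhindered equatorial one (12).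

**11 ⇒ 10 ⇒ 9 ⇒ 7 ⇒ 6 ⇒ 5 (C8–C9).** C8 is the only ring carbon the cycloaddition does not bring. It is added to the formyl carbon of 6 by methylenation (7) and anti-Markovnikov hydration (9), then turned into the bromide 10. This is done before C12 is activated, so that no alkene sits on C10 when the C12–O bond is ionised. 6 is the dihydro derivative of 5.

**5 ⇒ 3 + 4 (C10–C12 and C15–C17).** Cutting both bonds of the cyclohexene 5 gives the E-enal 3 and the symmetric diene 4. This is the place to cut because one concerted step then makes the quaternary C10, fixes C17 relative to it, and puts oxygen on both C12 and C15 with no regiochemical question.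

**3 ⇒ 1 + 2 (C10=C17).** The enal 3 is cut at its double bond into aldehyde 1 and the formyl-stabilised ylide 2, both commercial. The E geometry follows from the stabilised ylide.

## Alternatives that were turned down

**Alternative 1:** The disconnection is C7–C17, made on an achiral cyclohexadienone. The quinol malonate A1 (the methyl malonate of 4-hydroxy-4-methylcyclohexa-2,5-dienone, from p-cresol) would be desymmetrised by an intramolecular Michael addition under a bifunctional amine–thiourea catalyst: the malonate carbon (C7) attacks one of the two enantiotopic enone β-carbons (C17) and gives the cis-fused lactone enone A2.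
- For it: the C15 carbinol arrives complete, with methyl and oxygen, from an aromatic feedstock; C6 and C8 are both on C7 as carbonyl carbons; desymmetrisation of such dienones is a well-behaved reaction class.
- Against it: in A2 C10 is still a methylene next to the C12 ketone. The quaternary centre (C11 and the arm C9) would have to be built by two enolate alkylations on a cis-fused bicycle whose convex face does not obviously give the trans relation of C9 and C7. C8 enters at the carboxyl level inside the lactone and must be bonded to C9 and then reduced to a methylene. The C12 ketone must still become an equatorial neopentyl bromide, the same problem as in the chosen route.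
- Comparison: Alternative 1 is stronger at C15, which the chosen route has to reset through a ketone and a methyl addition. The chosen route offers instead C10, C17 and the trans disposition of both ring arms from one concerted step, which are the centres A2 leaves open, and it reaches the bicycle by a single alkylation.

**Alternative 2:** The disconnection is C10–C17 together with C15–O, in a cation–olefin cyclisation. In the bromohydrin acid A3 a Lewis acid would ionise the tertiary C10 hydroxyl with participation of the neighbouring bromine; the bromiranium ion is opened at C10 by the C15=C17 alkene and the carboxyl group closes onto C15, giving the bromo lactone A4.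
- For it: it is the only one of the four plans that installs the C12 bromide without substitution at a neopentyl carbon, and it passes the configuration of A3 directly to C10 and C12. On this point it is stronger than the chosen route.
- Against it: the cis-fused lactone of A4 needs C10 and the carboxyl oxygen to add to the same side of the E-alkene (C15–O axial). A concerted antiperiplanar closure leads to the trans lactone with C15 inverted, so the step must pass through a free C15 cation and its outcome at C15 is not secured. Bromiranium ions exchange bromine with alkenes, which erodes enantiopurity. A3 needs a stereodefined tertiary carbinol next to a secondary bromide and an E-trisubstituted alkene, a longer preparation than the one step to 3. A4 still lacks the five-membered ring (C8 and C9 are sp3 termini at different oxidation levels) and C6.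
- Comparison: the number of steps to the bicycle is equal or higher. The chosen route gives up the safer bromide of Alternative 2 for a key step whose stereochemical course, suprafacial addition to an E-alkene, is not in doubt.

**Alternative 3:** The disconnection is C4–C5, in the last C–C bond-forming step. In the diiodide A5 (vinyl iodide at C5 from hydrozirconation–iodination of an alkyne, primary neopentyl iodide at C4) zinc would insert at C4 and Pd(PPh3)4 would couple the two ends to A6, the C15 trimethylsilyl ether of the target.
- For it: it solves the alkene geometry most directly, since syn hydrometalation fixes it and cross-coupling keeps it. On this point it is at least as strong as the sigmatropic solution used here, and shorter.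
- Against it: the step closes only the outer ring and says nothing about the five stereocentres of the hydrindane, which would still need a route of their own. After zinc insertion at C4 of A5 the metal stands 1,3 to the C20 bromide across C2, the arrangement that zinc converts into a cyclopropane (Freund–Gustavson 1,3-elimination). Zinc and zerovalent palladium can also attack the two secondary bromides, and a neopentylzinc transmetallates slowly.
- Comparison: the chosen route keeps the idea of fixing the geometry before the ring exists, but does it by an Ireland–Claisen rearrangement while C20 is still a carbonyl carbon, so no low-valent metal meets a C–Br bond, and its key step answers the stereochemical core of the molecule.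

Key step: step 2

Remarks on the chemistry (assumptions):
- The atom labels C1 to C20 of the target are kept for all intermediates.
- The facial sense of the oxazaborolidinium catalyst is taken from the usual binding model for α-substituted enals; if the opposite sense were found, the mirror-image catalyst would be used with no other change.
- Compounds 1, 2, 4, 23 and 24 are taken as commercial.

## Route

Step 1
Reactants: 1 3-(tert-butyldimethylsilyloxy)propanal; 2 2-(triphenylphosphoranylidene)propanal
Product: 3 (E)-5-(tert-butyldimethylsilyloxy)-2-methylpent-2-enal
Conditions: toluene, 90 °C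
Reagents that add atoms: none
Why: Wittig olefination with a formyl-stabilised ylide, which gives the E-alkene (formyl carbon trans to the new chain); the product enal is much less electrophilic than 1, so a second addition is not expected.

Step 2
Reactants: 3 (E)-5-(tert-butyldimethylsilyloxy)-2-methylpent-2-enal; 4 (1E,3E)-buta-1,3-diene-1,4-diyl diacetate
Product: 5 (1S,2R,5S,6S)-2,5-diacetoxy-6-[2-(tert-butyldimethylsilyloxy)ethyl]-1-methylcyclohex-3-ene-1-carbaldehyde (formyl cis to both acetoxy groups and trans to the silyloxyethyl chain)
Conditions: 4 (2 equiv), (S)-1-(2-methylphenyl)-3,3-diphenyltetrahydro-1H,3H-pyrrolo[1,2-c][1,3,2]oxazaborole (20 mol%), (CF3SO2)2NH (20 mol%), CH2Cl2, −78 → −20 °C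
Reagents that add atoms: none
Why: The protonated oxazaborolidine is a strong chiral Lewis acid that binds the formyl oxygen of 3 and lowers the LUMO of the C10=C17 bond, so that diene 4 can add in a concerted, asynchronous [4+2] cycloaddition; the closest known reaction type is the oxazaborolidinium-catalysed Diels–Alder reaction of 2-methyl-2-enals with open-chain dienes, and 1,4-diacyloxybutadienes are established Diels–Alder dienes. The ring C10/C12/C13/C14/C15/C17 is closed intermolecularly by the two new bonds C10–C12 and C15–C17, formed suprafacially on both partners. Because the addition is suprafacial on the E-enal, methyl C11 and the C7 chain end cis and the formyl carbon C9 trans to C7, whatever the endo/exo ratio. The E,E geometry of 4 places the two acetoxy groups cis to each other, and the formyl-endo transition state places both cis to C9. The absolute configuration comes from the catalyst, which holds the enal s-trans with one face covered by an aryl group, so that 4 adds to the Re face at C10. The step needs enantioface control, which the catalyst supplies, and endo selectivity; it needs no regiocontrol because 4 is symmetric. Endo addition is expected because complexation strengthens the interaction of the carbonyl group with the diene, and with an open-chain diene the α-methyl group does not meet the clash that favours exo adducts with cyclopentadiene.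

Step 3
Reactants: 5 cycloadduct
Product: 6 saturated aldehyde (2,5-diacetoxy-6-[2-(tert-butyldimethylsilyloxy)ethyl]-1-methylcyclohexane-1-carbaldehyde, configuration as in 5)
Conditions: H2 (1 atm), Rh/Al2O3, EtOAc, 20 °C
Reagents that add atoms: none
Why: Heterogeneous hydrogenation of the cis-disubstituted ring alkene C13=C14; rhodium is chosen because it saturates the alkene without the hydrogenolysis of allylic C–O bonds that palladium tends to cause, and the neopentyl aldehyde is not reduced at atmospheric pressure.

Step 4
Reactants: 6 saturated aldehyde
Product: 7 vinyl diacetate (C9=C8 in place of the formyl group of 6)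
Conditions: Ph3PCH3Br, KN(SiMe3)2, THF, −78 → 0 °C
Reagents that add atoms: methyltriphenylphosphonium bromide, C[P+](c1ccccc1)(c1ccccc1)c1ccccc1.[Br-]
Why: Wittig methylenation; the aldehyde has no α-hydrogen (C10 is quaternary), so neither enolisation nor β-elimination of acetate can occur, and at low temperature the ylide should attack the aldehyde much faster than the two acetates.

Step 5
Reactants: 7 vinyl diacetate
Product: 9 primary alcohol (C8–OH) diacetate, via B-alkyl-9-borabicyclononane 8 (not isolated)
Conditions: 9-BBN, THF, 0 → 20 °C; then H2O2, aq. NaOAc, 0 °C
Reagents that add atoms: hydrogen peroxide, OO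
Why: Anti-Markovnikov hydroboration–oxidation; the bulky borane puts boron on the terminal C8 of a vinyl group on a quaternary carbon, esters tolerate 9-BBN, and the buffered peroxide work-up spares the acetates.

Step 6
Reactants: 9 primary alcohol diacetate
Product: 10 primary bromide (C8–Br) diacetate
Conditions: CBr4, PPh3, CH2Cl2, 0 °C
Reagents that add atoms: tetrabromomethane, BrC(Br)(Br)Br
Why: Appel bromination; SN2 displacement of the oxyphosphonium group at the unhindered primary C8, with acetates and silyl ether untouched.

Step 7
Reactants: 10 primary bromide diacetate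
Product: 11 bromo diol (C12–OH and C15–OH free)
Conditions: i-Bu2AlH (5 equiv), CH2Cl2, −78 °C; aq. potassium sodium tartrate
Reagents that add atoms: none
Why: Reductive cleavage of both acetates by i-Bu2AlH; the oxygens are released as aluminium alkoxides, which are not nucleophilic, whereas carbonate in methanol would generate a free C12 alkoxide that can displace the C8 bromide to form a tetrahydrofuran; alkyl bromide and silyl ether are inert at −78 °C.

Step 8
Reactants: 11 bromo diol
Product: 12 C15 triethylsilyl ether (C12–OH free)
Conditions: Et3SiCl (1.05 equiv), imidazole, CH2Cl2, −40 → 0 °C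
Reagents that add atoms: chlorotriethylsilane, CC[Si](Cl)(CC)CC
Why: Selective silylation; in the chair with C11 axial the C15 hydroxyl is equatorial and flanked by a CH, while the C12 hydroxyl is axial and neopentyl, so the silyl chloride should take C15 only.

Step 9
Reactants: 12 C15 triethylsilyl ether
Product: 13 dibromide (C12–Br equatorial and cis to C11, C15 triethylsilyl ether)
Conditions: CBr4, PPh3, 2,6-lutidine, toluene, 0 → 60 °C
Reagents that add atoms: tetrabromomethane, BrC(Br)(Br)Br
Why: Appel bromination with inversion (SN2 on the oxyphosphonium ion), a transformation known for axial hydroxyls next to quaternary carbons. The chair is locked, because the other chair would put the C9 arm and the C15 silyloxy group 1,3-diaxial, so the leaving group is axial and bromide approaches along the equatorial direction. C10 carries no alkene or other cation-stabilising group at this stage, which disfavours a methyl shift.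

Step 10
Reactants: 13 dibromide C15 triethylsilyl ether
Product: 14 dibromo alcohol (C15–OH free)
Conditions: pyridinium p-toluenesulfonate (cat.), MeOH/CH2Cl2, 0 °C
Reagents that add atoms: none
Why: Acid-catalysed methanolysis; a secondary triethylsilyl ether is cleaved much faster than the primary tert-butyldimethylsilyl ether at C6, and the bromides are inert.

Step 11
Reactants: 14 dibromo alcohol
Product: 15 dibromo ketone (C15=O)
Conditions: Dess–Martin periodinane, NaHCO3, CH2Cl2, 20 °C
Reagents that add atoms: none
Why: Dess–Martin oxidation under buffered, non-basic conditions, so C17 is not epimerised and the C12 bromide is not lost by 1,3-elimination; the trans-diequatorial arrangement of the arms is in any case the stable one.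

Step 12
Reactants: 15 dibromo ketone
Product: 16 tertiary alcohol (C15: hydroxyl axial and cis to C11, methyl C16 equatorial)
Conditions: MeMgBr, CeCl3 (anhydrous), THF, −78 °C; aq. NH4Cl
Reagents that add atoms: methylmagnesium bromide, C[Mg]Br
Why: Organocerium addition to a ketone. The chair of 15 is locked by the equatorial C12 bromide and the two equatorial arms, the axial C11 stands 1,3 to C15 and blocks axial attack, and the methyl group therefore enters equatorially, as with 3-axially substituted cyclohexanones. CeCl3 suppresses enolisation and the reagent leaves the alkyl bromides alone at −78 °C.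

Step 13
Reactants: 16 tertiary alcohol
Product: 17 bis(silyl ether) (C15–OSi(t-Bu)Me2 and C6–OSi(t-Bu)Me2)
Conditions: t-BuMe2SiOSO2CF3, 2,6-lutidine, CH2Cl2, 0 → 20 °C
Reagents that add atoms: tert-butyldimethylsilyl trifluoromethanesulfonate, CC(C)(C)[Si](C)(C)OS(=O)(=O)C(F)(F)F
Why: Silylation of a hindered tertiary alcohol with a silyl triflate; the protection is needed because a free C15 hydroxyl would trap the later C6 aldehyde as a lactol.

Step 14
Reactants: 17 bis(silyl ether)
Product: 18 primary alcohol (C6–OH)
Conditions: HF·pyridine, pyridine, THF, 0 °C
Reagents that add atoms: none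
Why: Buffered fluoride cleavage is governed by steric access, so the primary silyl ether is removed while the tertiary one, 1,3-diaxial to C11, stays.

Step 15
Reactants: 18 primary alcohol
Product: 19 bromo aldehyde (C6 aldehyde, C8–Br)
Conditions: Dess–Martin periodinane, NaHCO3, CH2Cl2, 20 °C
Reagents that add atoms: none
Why: Dess–Martin oxidation of a primary alcohol to the aldehyde without over-oxidation and without affecting bromides or the silyl ether.

Step 16
Reactants: 19 bromo aldehyde
Product: 22 trans-hydrindane aldehyde (C6 formyl on C7 cis to H17), via N-cyclohexyl imine 20 (not isolated), via bicyclic N-cyclohexyl imine 21 (not isolated)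
Conditions: c-C6H11NH2, 4 Å molecular sieves, Et2O, 20 °C; LiN(i-Pr)2, THF, −78 → 0 °C; aq. (CO2H)2, THF, 20 °C
Reagents that add atoms: none
Why: Intramolecular Stork metalloenamine alkylation: the lithiated imine is nucleophilic at C7 and displaces the primary C8 bromide in a 5-exo-tet closure of the ring C7/C8/C9/C10/C17, trans-fused because both arms are equatorial. In the transition state the C6 unit turns away from the axial C11 and the axial C15 silyloxy group, which sets C7 with C6 cis to H17. The same isomer is the more stable one, so equilibration of the aldehyde during hydrolysis works in the same direction.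

Step 17
Reactants: 23 2,3-dibromoprop-1-ene; 24 (4-methoxyphenyl)methanol
Product: 25 1-{[(2-bromoprop-2-en-1-yl)oxy]methyl}-4-methoxybenzene
Conditions: NaH, THF, 0 → 20 °C
Reagents that add atoms: none
Why: Williamson ether synthesis; the alkoxide displaces the allylic bromide, the vinylic bromide being inert to SN2.

Step 18
Reactants: 22 trans-hydrindane aldehyde; 25 1-{[(2-bromoprop-2-en-1-yl)oxy]methyl}-4-methoxybenzene
Product: 27 allylic alcohol (C6–OH, both C6 epimers; C5=C4H2, C18–O-4-methoxybenzyl), via 2-lithioallyl ether 26 (not isolated)
Conditions: 25, t-BuLi (2 equiv), Et2O, −78 °C; then 22, −78 °C; aq. NH4Cl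
Reagents that add atoms: none
Why: Bromine–lithium exchange gives the alkenyllithium, which is stable at −78 °C and adds 1,2 to the aldehyde faster than it deprotonates C7; both C6 epimers are carried on because C6 becomes sp2 in step 20.

Step 19
Reactants: 27 allylic alcohol
Product: 28 isobutyrate (2-methylpropanoate of the C6 hydroxyl)
Conditions: i-PrCOCl, pyridine, 4-(dimethylamino)pyridine (cat.), CH2Cl2, 0 → 20 °C
Reagents that add atoms: 2-methylpropanoyl chloride, CC(C)C(Cl)=O
Why: Acylation of a secondary alcohol under nucleophilic catalysis; it installs the C2/C20 unit with both methyl groups.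

Step 20
Reactants: 28 isobutyrate
Product: 31 carboxylic acid (C20 acid on quaternary C2; C5=C6 with C4 trans to C7), via silyl ketene acetal 29 (not isolated), via trimethylsilyl ester 30 (not isolated)
Conditions: LiN(i-Pr)2, Me3SiCl, THF, −78 → 65 °C; then 1 M HCl (aq), 20 °C
Reagents that add atoms: none
Why: Ireland–Claisen rearrangement: the silyl ketene acetal has two identical methyl groups on its terminus, so enolate geometry does not matter, and the [3,3] shift forms C2–C4 and the quaternary C2. The chair transition state keeps the large C7 substituent on C6 equatorial, which places C4 trans to C7 on the new C5=C6 bond (the descriptor in 31 is Z only because C18 bears oxygen). Both C6 epimers of 28 converge on the same alkene.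

Step 21
Reactants: 31 carboxylic acid
Product: 32 methyl ketone (C20=O with methyl C19)
Conditions: MeLi (3.5 equiv), Et2O, 0 → 20 °C; inverse quench into aq. NH4Cl
Reagents that add atoms: methyllithium, [Li]C
Why: Addition of methyllithium to a lithium carboxylate; the dilithium gem-diolate survives until work-up, so the ketone is released only after the reagent is destroyed, a standard route to methyl ketones from acids next to a quaternary carbon.

Step 22
Reactants: 32 methyl ketone
Product: 33 allylic alcohol (C18–OH)
Conditions: DDQ, CH2Cl2/pH 7 buffer, 0 °C
Reagents that add atoms: none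
Why: Oxidative cleavage of the 4-methoxybenzyl ether by hydride abstraction and hydrolysis; silyl ether, bromide, ketone and the isolated alkene are not affected at 0 °C.

Step 23
Reactants: 33 allylic alcohol
Product: 34 allylic chloride (C18–Cl)
Conditions: PPh3, CCl4, CH2Cl2, 20 °C
Reagents that add atoms: tetrachloromethane, ClC(Cl)(Cl)Cl
Why: Appel chlorination of a primary allylic alcohol, which gives the primary chloride without allylic transposition, so the geometry of C5=C6 is kept.

Step 24
Reactants: 34 allylic chloride
Product: 35 cyclohexanone (ring C2/C4/C5/C18/C19/C20 closed, C20=O, E-alkene)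
Conditions: LiN(SiMe3)2, THF, −78 → 25 °C
Reagents that add atoms: none
Why: Intramolecular enolate alkylation: the ketone can enolise only toward C19 because C2 is quaternary, and the lithium enolate displaces the allylic chloride at C18 in a 6-(enolendo)-exo-tet closure, the mode known to give cyclohexanones by C-alkylation. The alkene is not a reacting centre, so C4 stays trans to C7, which is now the E descriptor.

Step 25
Reactants: 35 cyclohexanone
Product: 36 (R)-configured C20 alcohol
Conditions: (S)-1-methyl-3,3-diphenyltetrahydro-1H,3H-pyrrolo[1,2-c][1,3,2]oxazaborole (20 mol%), BH3·SMe2, THF, −20 °C; MeOH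
Reagents that add atoms: none
Why: Corey–Bakshi–Shibata reduction; the ketone has a large quaternary side (C2) and a small methylene side (C19), the substitution pattern for which the (S)-catalyst delivers hydride to give the (R)-alcohol, and the catalysed reduction is much faster than hydroboration of the hindered trisubstituted alkene.

Step 26
Reactants: 36 (R)-configured C20 alcohol
Product: 37 tert-butyldimethylsilyl ether of the target (C20–Br, S)
Conditions: CBr4, PPh3, 2,6-lutidine, toluene, 0 → 60 °C
Reagents that add atoms: tetrabromomethane, BrC(Br)(Br)Br
Why: Appel bromination with inversion, as in step 9; the flexible ring can place the oxyphosphonium group axial so that bromide enters along the equatorial direction next to the gem-dimethyl carbon, and the protected tertiary alcohol and the C12 bromide do not take part.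

Step 27
Reactants: 37 tert-butyldimethylsilyl ether of the target
Product: 38 (3S,3aS,4R,7S,7aS)-7-bromo-3-{(E)-[(4S)-4-bromo-3,3-dimethylcyclohexylidene]methyl}-4,7a-dimethyloctahydro-1H-inden-4-ol (the target CNP0119865.1)
Conditions: HF·pyridine, THF, 0 → 40 °C
Reagents that add atoms: none
Why: Fluoride cleavage of the tertiary silyl ether; the reagent is not basic, so the two bromides are not eliminated, and it is too weak an acid to dehydrate the tertiary alcohol or move the alkene.

## Compound list

1 | 3-(tert-butyldimethylsilyloxy)propanal | O=CCCO[Si](C)(C)C(C)(C)C | starting material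
2 | 2-(triphenylphosphoranylidene)propanal | CC(C=O)=P(c1ccccc1)(c1ccccc1)c1ccccc1 | starting material
3 | (E)-5-(tert-butyldimethylsilyloxy)-2-methylpent-2-enal | O=C/C(C)=C/CCO[Si](C)(C)C(C)(C)C | intermediate
4 | (1E,3E)-buta-1,3-diene-1,4-diyl diacetate | CC(=O)O/C=C/C=C/OC(C)=O | starting material
5 | (1S,2R,5S,6S)-2,5-diacetoxy-6-[2-(tert-butyldimethylsilyloxy)ethyl]-1-methylcyclohex-3-ene-1-carbaldehyde | O=C[C@]1(C)[C@H](OC(C)=O)C=C[C@H](OC(C)=O)[C@H]1CCO[Si](C)(C)C(C)(C)C | intermediate
6 | saturated aldehyde (dihydro-5) | O=C[C@]1(C)[C@H](OC(C)=O)CC[C@H](OC(C)=O)[C@H]1CCO[Si](C)(C)C(C)(C)C | intermediate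
7 | vinyl diacetate (C9=C8) | C=C[C@]1(C)[C@H](OC(C)=O)CC[C@H](OC(C)=O)[C@H]1CCO[Si](C)(C)C(C)(C)C | intermediate
8 | B-alkyl-9-borabicyclo[3.3.1]nonane (boron on C8) | B1(CC[C@]2(C)[C@H](OC(C)=O)CC[C@H](OC(C)=O)[C@H]2CCO[Si](C)(C)C(C)(C)C)C3CCCC1CCC3 | intermediate
9 | primary alcohol (C8–OH) diacetate | OCC[C@]1(C)[C@H](OC(C)=O)CC[C@H](OC(C)=O)[C@H]1CCO[Si](C)(C)C(C)(C)C | intermediate
10 | primary bromide (C8–Br) diacetate | BrCC[C@]1(C)[C@H](OC(C)=O)CC[C@H](OC(C)=O)[C@H]1CCO[Si](C)(C)C(C)(C)C | intermediate
11 | bromo diol (C12–OH, C15–OH) | BrCC[C@]1(C)[C@H](O)CC[C@H](O)[C@H]1CCO[Si](C)(C)C(C)(C)C | intermediate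
12 | C15 triethylsilyl ether, C12 alcohol | BrCC[C@]1(C)[C@H](O)CC[C@H](O[Si](CC)(CC)CC)[C@H]1CCO[Si](C)(C)C(C)(C)C | intermediate
13 | dibromide (C12–Br inverted), C15 triethylsilyl ether | BrCC[C@]1(C)[C@@H](Br)CC[C@H](O[Si](CC)(CC)CC)[C@H]1CCO[Si](C)(C)C(C)(C)C | intermediate
14 | dibromo alcohol (C15–OH) | BrCC[C@]1(C)[C@@H](Br)CC[C@H](O)[C@H]1CCO[Si](C)(C)C(C)(C)C | intermediate
15 | dibromo ketone (C15=O) | BrCC[C@]1(C)[C@@H](Br)CCC(=O)[C@H]1CCO[Si](C)(C)C(C)(C)C | intermediate
16 | tertiary alcohol (C15 methyl carbinol) | BrCC[C@]1(C)[C@@H](Br)CC[C@@](C)(O)[C@H]1CCO[Si](C)(C)C(C)(C)C | intermediate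
17 | bis(tert-butyldimethylsilyl ether) | BrCC[C@]1(C)[C@@H](Br)CC[C@@](C)(O[Si](C)(C)C(C)(C)C)[C@H]1CCO[Si](C)(C)C(C)(C)C | intermediate
18 | primary alcohol (C6–OH) | BrCC[C@]1(C)[C@@H](Br)CC[C@@](C)(O[Si](C)(C)C(C)(C)C)[C@H]1CCO | intermediate
19 | bromo aldehyde (C6 aldehyde) | BrCC[C@]1(C)[C@@H](Br)CC[C@@](C)(O[Si](C)(C)C(C)(C)C)[C@H]1CC=O | intermediate
20 | N-cyclohexyl imine of 19 | BrCC[C@]1(C)[C@@H](Br)CC[C@@](C)(O[Si](C)(C)C(C)(C)C)[C@H]1C/C=N/C2CCCCC2 | intermediate
21 | N-cyclohexyl imine of 22 | C1CCCCC1/N=C/[C@@H]2CC[C@]3(C)[C@@H](Br)CC[C@@](C)(O[Si](C)(C)C(C)(C)C)[C@@H]23 | intermediate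
22 | trans-hydrindane aldehyde (configuration of the bicycle as in 38) | O=C[C@@H]1CC[C@]2(C)[C@@H](Br)CC[C@@](C)(O[Si](C)(C)C(C)(C)C)[C@@H]12 | intermediate
23 | 2,3-dibromoprop-1-ene | BrCC(Br)=C | starting material
24 | (4-methoxyphenyl)methanol | COc1ccc(CO)cc1 | starting material
25 | 1-{[(2-bromoprop-2-en-1-yl)oxy]methyl}-4-methoxybenzene | BrC(=C)COCc1ccc(OC)cc1 | intermediate
26 | 2-lithioallyl 4-methoxybenzyl ether | [Li]C(=C)COCc1ccc(OC)cc1 | intermediate
27 | allylic alcohol (C6–OH, both epimers) | OC(C(=C)COCc1ccc(OC)cc1)[C@@H]2CC[C@]3(C)[C@@H](Br)CC[C@@](C)(O[Si](C)(C)C(C)(C)C)[C@@H]23 | intermediate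
28 | isobutyrate of 27 | CC(C)C(=O)OC(C(=C)COCc1ccc(OC)cc1)[C@@H]2CC[C@]3(C)[C@@H](Br)CC[C@@](C)(O[Si](C)(C)C(C)(C)C)[C@@H]23 | intermediate
29 | trimethylsilyl ketene acetal of 28 | CC(C)=C(O[Si](C)(C)C)OC(C(=C)COCc1ccc(OC)cc1)[C@@H]2CC[C@]3(C)[C@@H](Br)CC[C@@](C)(O[Si](C)(C)C(C)(C)C)[C@@H]23 | intermediate
30 | trimethylsilyl ester of 31 | C[Si](C)(C)OC(=O)C(C)(C)C/C(COCc1ccc(OC)cc1)=C/[C@@H]2CC[C@]3(C)[C@@H](Br)CC[C@@](C)(O[Si](C)(C)C(C)(C)C)[C@@H]23 | intermediate
31 | carboxylic acid (C20 acid, C4 trans to C7) | OC(=O)C(C)(C)C/C(COCc1ccc(OC)cc1)=C/[C@@H]2CC[C@]3(C)[C@@H](Br)CC[C@@](C)(O[Si](C)(C)C(C)(C)C)[C@@H]23 | intermediate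
32 | methyl ketone | CC(=O)C(C)(C)C/C(COCc1ccc(OC)cc1)=C/[C@@H]2CC[C@]3(C)[C@@H](Br)CC[C@@](C)(O[Si](C)(C)C(C)(C)C)[C@@H]23 | intermediate
33 | allylic alcohol (C18–OH) | CC(=O)C(C)(C)C/C(CO)=C/[C@@H]1CC[C@]2(C)[C@@H](Br)CC[C@@](C)(O[Si](C)(C)C(C)(C)C)[C@@H]12 | intermediate
34 | allylic chloride (C18–Cl) | CC(=O)C(C)(C)C/C(CCl)=C/[C@@H]1CC[C@]2(C)[C@@H](Br)CC[C@@](C)(O[Si](C)(C)C(C)(C)C)[C@@H]12 | intermediate
35 | cyclohexanone (C20=O, E-alkene) | CC1(C)C/C(=C/[C@@H]2CC[C@]3(C)[C@@H](Br)CC[C@@](C)(O[Si](C)(C)C(C)(C)C)[C@@H]23)CCC1=O | intermediate
36 | (R)-C20 alcohol | CC1(C)C/C(=C/[C@@H]2CC[C@]3(C)[C@@H](Br)CC[C@@](C)(O[Si](C)(C)C(C)(C)C)[C@@H]23)CC[C@H]1O | intermediate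
37 | C15 tert-butyldimethylsilyl ether of the target | CC1(C)C/C(=C/[C@@H]2CC[C@]3(C)[C@@H](Br)CC[C@@](C)(O[Si](C)(C)C(C)(C)C)[C@@H]23)CC[C@@H]1Br | intermediate
38 | (3S,3aS,4R,7S,7aS)-7-bromo-3-{(E)-[(4S)-4-bromo-3,3-dimethylcyclohexylidene]methyl}-4,7a-dimethyloctahydro-1H-inden-4-ol | CC1(C)C/C(=C/[C@@H]2CC[C@]3(C)[C@@H](Br)CC[C@@](C)(O)[C@@H]23)CC[C@@H]1Br | target

## Step count and least certain steps

Total: 27 steps. Longest linear sequence: 26 steps (steps 1–16 and 18–27); step 17 is a one-step side branch.

**Step 2 (key step).** The most likely failure is insufficient reactivity: the enal is β-substituted and α-branched, the acyloxy diene is only weakly nucleophilic, its ester carbonyls can compete for the Lewis acid, and the acid can consume the diene before cycloaddition. A share of exo addition would also put the C12 oxygen on the wrong face. The fallback gives up catalysis. It sets out from 3 and 4, which are combined without catalyst under high pressure (about 12 kbar, CH2Cl2, 20 °C). This should give the endo adduct as the racemate, that is 5 together with the mirror-image adduct F1. Condensation of the formyl group with (1R,2R)-N,N′-dimethyl-1,2-diphenylethane-1,2-diamine then gives two diastereomeric aminals, the imidazolidine of 5 F2 and the imidazolidine of the mirror-image adduct F3, which are separated by chromatography. Mild aqueous acid on F2 releases 5, where the route is rejoined.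

**Step 8.** Incomplete discrimination between the two secondary hydroxyls, or silyl transfer between them, would lower the yield and carry the wrong regioisomer into the bromination. The fallback replaces selective protection by selective oxidation. It sets out from 11, which is oxidised with 2,2,6,6-tetramethylpiperidin-1-oxyl (cat.) and PhI(OAc)2; this oxidant discriminates strongly against hindered carbinols and should give the hydroxy ketone F4 (C15=O, C12–OH). Bromination of F4 with CBr4 and PPh3 at 0–25 °C, with only a slight excess of reagent so that the ketone is not olefinated, leads directly to 15, where the route is rejoined.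

**Step 9.** At a neopentyl carbon the substitution is slow. Loss of the activated oxygen by elimination toward C13, or with migration of the antiperiplanar methyl group from C10, can overtake it. The fallback separates activation from substitution. It sets out from 12, which is converted with (CF3SO2)2O and pyridine in CH2Cl2 at −30 °C into the C12 trifluoromethanesulfonate F5. The isolated sulfonate is then displaced with tetrabutylammonium bromide in toluene at 0 → 20 °C, a non-ionising medium with a soluble, non-basic bromide and no phosphorus species, to give 13, where the route is rejoined.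

**Step 16.** Imine formation may be incomplete beside the primary bromide, the strong base may cause elimination at C8, and the aldehyde may emerge as a mixture at C7 after hydrolysis. The fallback moves the ring closure to an ester enolate. It sets out from 19, which is oxidised with NaClO2, NaH2PO4 and 2-methylbut-2-ene to the carboxylic acid F6 and esterified with Me3SiCHN2 to the methyl ester F7. LiN(i-Pr)2 in THF at −78 → 0 °C closes the ring to the trans-hydrindane methyl ester F8, which can be equilibrated at C7 with NaOMe in MeOH if needed. i-Bu2AlH at −78 °C reduces F8 to 22, where the route is rejoined.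

**Step 26.** As in step 9, elimination toward C19 or a methyl shift from C2 may compete with substitution, and here transannular participation of the C5=C6 bond is an additional exit. The fallback avoids substitution at C20 altogether, at the price of reagent control. It sets out from 35, which is condensed with hydrazine to the hydrazone F9 and converted with CuBr2 and Et3N in MeOH into the C20 gem-dibromide F10. One equivalent of Bu3SnH with Et3B/O2 at −78 → 0 °C removes one bromine, the gem-dibromide reacting faster than the C12 bromide. This should give 37 together with the C20 epimer F11, which is separated by chromatography; the route is rejoined at 37.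

## Further compounds

F1 | step 2 | mirror-image adduct (enantiomer of 5) | O=C[C@@]1(C)[C@@H](OC(C)=O)C=C[C@@H](OC(C)=O)[C@@H]1CCO[Si](C)(C)C(C)(C)C
F2 | step 2 | (4R,5R)-1,3-dimethyl-4,5-diphenylimidazolidine (aminal) of 5 | CN1[C@H](c2ccccc2)[C@@H](c2ccccc2)N(C)C1[C@]3(C)[C@H](OC(C)=O)C=C[C@H](OC(C)=O)[C@H]3CCO[Si](C)(C)C(C)(C)C
F3 | step 2 | (4R,5R)-1,3-dimethyl-4,5-diphenylimidazolidine (aminal) of the mirror-image adduct | CN1[C@H](c2ccccc2)[C@@H](c2ccccc2)N(C)C1[C@@]3(C)[C@@H](OC(C)=O)C=C[C@@H](OC(C)=O)[C@@H]3CCO[Si](C)(C)C(C)(C)C
F4 | step 8 | hydroxy ketone (C15=O, C12–OH, C8–Br) | BrCC[C@]1(C)[C@H](O)CCC(=O)[C@H]1CCO[Si](C)(C)C(C)(C)C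
F5 | step 9 | C12 trifluoromethanesulfonate of 12 | BrCC[C@]1(C)[C@H](OS(=O)(=O)C(F)(F)F)CC[C@H](O[Si](CC)(CC)CC)[C@H]1CCO[Si](C)(C)C(C)(C)C
F6 | step 16 | carboxylic acid (C6) from 19 | BrCC[C@]1(C)[C@@H](Br)CC[C@@](C)(O[Si](C)(C)C(C)(C)C)[C@H]1CC(=O)O
F7 | step 16 | methyl ester of F6 | BrCC[C@]1(C)[C@@H](Br)CC[C@@](C)(O[Si](C)(C)C(C)(C)C)[C@H]1CC(=O)OC
F8 | step 16 | trans-hydrindane methyl ester | COC(=O)[C@@H]1CC[C@]2(C)[C@@H](Br)CC[C@@](C)(O[Si](C)(C)C(C)(C)C)[C@@H]12
F9 | step 26 | hydrazone of 35 | CC1(C)C/C(=C/[C@@H]2CC[C@]3(C)[C@@H](Br)CC[C@@](C)(O[Si](C)(C)C(C)(C)C)[C@@H]23)CCC1=NN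
F10 | step 26 | C20 gem-dibromide | CC1(C)C/C(=C/[C@@H]2CC[C@]3(C)[C@@H](Br)CC[C@@](C)(O[Si](C)(C)C(C)(C)C)[C@@H]23)CCC1(Br)Br
F11 | step 26 | C20 epimer of 37 | CC1(C)C/C(=C/[C@@H]2CC[C@]3(C)[C@@H](Br)CC[C@@](C)(O[Si](C)(C)C(C)(C)C)[C@@H]23)CC[C@H]1Br
A1 | alternative 1 | methyl 1-methyl-4-oxocyclohexa-2,5-dien-1-yl malonate (quinol malonate) | COC(=O)CC(=O)OC1(C)C=CC(=O)C=C1
A2 | alternative 1 | cis-fused bicyclic lactone enone | COC(=O)[C@H]2C(=O)O[C@]3(C)C=CC(=O)C[C@H]23
A3 | alternative 2 | (E)-7-bromo-9-(tert-butyldiphenylsilyloxy)-8-hydroxy-4,8-dimethylnon-3-enoic acid (bromohydrin acid) | CC(C)(C)[Si](c1ccccc1)(c1ccccc1)OC[C@](O)(C)[C@@H](Br)CC/C(C)=C/CC(=O)O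
A4 | alternative 2 | cis-fused bromo lactone | CC(C)(C)[Si](c1ccccc1)(c1ccccc1)OC[C@]3(C)[C@@H](Br)CC[C@@](C)(OC(=O)C4)[C@@H]43
A5 | alternative 3 | open-chain diiodide (vinyl iodide at C5, primary iodide at C4), C15 trimethylsilyl ether | ICC(C)(C)[C@@H](Br)CC\C(I)=C/[C@@H]2CC[C@]3(C)[C@@H](Br)CC[C@@](C)(O[Si](C)(C)C)[C@@H]23
A6 | alternative 3 | C15 trimethylsilyl ether of the target | CC1(C)C/C(=C/[C@@H]2CC[C@]3(C)[C@@H](Br)CC[C@@](C)(O[Si](C)(C)C)[C@@H]23)CC[C@@H]1Br
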